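**One step.** In a one-step world the ratio of target to other capture product would stand still, but here starting material feeds an intermediate for which two nucleophiles compete, and the second of them must first come out of the gas.

| flask | starting material | first nucleophile | gas | remark | time |
|---|---|---|---|---|---|
| Wednesday's | 1.5 M | 3 M | 200 mM (held) | run made earlier |  |
| flask | 1.5 M | 1.50 M | 200 mM (held) |  | 25 h |

Wednesday's run (percent of the starting material charged)

| time / h | target / % | other capture product / % |
|---|---|---|
| 0.500 | 2.8 | 0.5 |
| 1.00 | 4.9 | 0 |
| 1.50 | 8.5 | 0 |
| 2.00 | 10.6 | 0.2 |
| 2.50 | 13.8 | 0 |

(each reading ± 0.5 percentage points)

- what is said of target includes crystals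
- crystals is a solid; its amount is given per volume of the solution
- at the start none of second nucleophile is dissolved
- the numbers in the tables scatter with a standard deviation of 0.5 percentage points
- steps thought possible: gas <-> second nucleophile; first nucleophile -> decomposition product; second nucleophile + intermediate -> other capture product; starting material <-> intermediate; crystals <-> target; first nucleophile + intermediate -> target

1. ratio of target to other capture product at 20 min
2. ratio of target to other capture product at 3.0 h
3. ratio of target to other capture product at 25 h
4. which of target and other capture product there is more of at 25 h

**Fastest rung.** In Wednesday's run target already reads 2.8% at 0.500 h, with no visible lag, so I treat the intermediate as a scarce species in quasi-steady state, used about as fast as it is made, and each capture as a choice between the two nucleophiles. Wednesday's other capture product stands nowhere clear of the scatter, so I cap it at 1.00% at 2.50 h, twice its highest reading. Target is then 13.8 times that cap, and with second nucleophile taken at its saturation this gives σ = 0.920, the selectivity factor: the capture rate of first nucleophile over that of second nucleophile at equal concentration.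

**Middle rung.** The readings do not time the filling with second nucleophile. Your flask's ratio at saturation, with first nucleophile unspent, is S = σ times charge over saturation, 6.90, and at 20 min and 3.0 h I expect it above S, by a margin I cannot read.

**Slowest rung.** Work with f, the fraction of first nucleophile left. If it leaves by way of target, and second nucleophile is held at saturation, the accumulated ratio is S(1 − f)/ln(1/f). Reckoned from its last target reading, Wednesday's starting material drains at about 0.0594 /h, a time of 16.8 h, far longer than the first reading. Your flask has half Wednesday's first nucleophile, so I let it drain between half that rate and that rate. With equal charges, starting material's fraction left stands in for f, between 22.7% and 47.6%. My ratio at 25 h is thus 3.59 to 4.87, with target ahead.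

**The forecast.** The forecast gave 200, 25 and 3, below my range at the end, with target ahead, and called the last figure “poorly constrained because neither the gas uptake rate nor the decomposition rate has been measured”.

**The result.** The flask gives 46.0, 10.5 and 5.34, with target ahead, and at 25.0 h it holds 45% of its first nucleophile charge.

gas ⇌ second nucleophile, rate k1*(csat - [second nucleophile]) (kL = 0.841 /h); first nucleophile → decomposition product (k = 9.72 × 10⁻⁵ /h); second nucleophile + intermediate → other capture product (k = 4.20 /M/h); starting material ⇌ intermediate (K = 0.0195, k = 0.0796 /h); crystals ⇌ target, rate k5*(cs5 - [target]) while solid is left; crystals form when [target] > cs5 (solubility = 31.0 mM, k = 1.52 /h); first nucleophile + intermediate → target (k = 3.91 /M/h) That fraction put into the rule gives 4.75. The neighbour charged with 0.38 M of first nucleophile has S = 1.75 and keeps 20.6% of its charge at 25.0 h, so the rule gives 0.879 there, and its simulated ratio is 1.01.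

The runs come from a simulation for substances that don't exist; the scatter is artificial.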